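**Retrosynthetic overview**

1. The C2-symmetric cyclobutane (C8–C8', C9–C9') is opened by a retro-[2+2] into two molecules of the dienolide monomer, chloranthalactone A. Its butenolide (C7–C11, C8–O) comes from a C8 silyl enol ether and ethyl pyruvate, and its C4=CH2 from a C4 ketone.
2. The strategy rests on the cyclopropane C1–C2–C3, which sits on the β face of five-membered ring A (C1, C3, C4, C5, C10), syn to the C14 methyl on C10, with C3 next to C4. In a six-membered ring A with a C4 ketone, C1 and C3 are 1,3-related, so the C1–C3 bond is made by the C3 enolate carbon displacing an equatorial 1β-mesylate (ring contraction 6 → 5 + 3).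
3. The trans-decalin 4-ketone 1β-mesylate comes from a 1,4-dione that is differentiated by reduction, selective sulfonylation and re-oxidation. The dione comes from a quinone Diels–Alder adduct (bonds C5–C6 and C9–C10), whose silyl enol ether is kept throughout as the latent C8 ketone.
4. Ring order: ring A (quinone) → ring B (Diels–Alder) → cyclopropane with contraction of ring A (key step) → butenolide → cyclobutane (dimerisation).

Key step: step 8

Remark: lindenane numbering is used throughout (C10 quaternary with the C14 methyl, C5 the ring-fusion CH, ring A = C1–C5 and C10, ring B = C5–C10); β is the face of the C14 methyl.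
Remark: the (S)-configured oxazaborolidinium ion is assumed to deliver the 10β-methyl antipode 5; should the facial sense prove opposite, the (R)-catalyst is used with no other change.

**Step 1**
Reactants: 1 but-3-en-2-one; 2 triisopropylsilyl trifluoromethanesulfonate
Product: 3 2-(triisopropylsilyloxy)buta-1,3-diene
Conditions: Et3N, CH2Cl2, 0 °C → rt
Reagents that add atoms: triisopropylsilyl trifluoromethanesulfonate (2), CC(C)[Si](C(C)C)(C(C)C)OS(=O)(=O)C(F)(F)F
Why: Soft enolisation and O-silylation of the methyl ketone (silyl dienol ether formation from an enone with a silyl triflate and an amine base) should give the cross-conjugated 2-silyloxy diene; no stereocentre is formed.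

**Step 2**
Reactants: 3 2-(triisopropylsilyloxy)buta-1,3-diene; 4 2-methoxy-5-methyl-1,4-benzoquinone
Product: 5 cis-fused adduct (5β-H,10β-CH3)-3-methoxy-10-methyl-8-(triisopropylsilyloxy)decalin-2,7-diene-1,4-dione
Conditions: (S)-tetrahydro-1-(2-methylphenyl)-3,3-diphenyl-1H,3H-pyrrolo[1,2-c][1,3,2]oxazaborole (20 mol %), HNTf2 (20 mol %), CH2Cl2, −78 → −40 °C
Reagents that add atoms: 2-(triisopropylsilyloxy)buta-1,3-diene (3), C=CC(=C)O[Si](C(C)C)(C(C)C)C(C)C
Why: Catalytic enantioselective quinone Diels–Alder reaction: the methoxy-bearing alkene of 4 is a deactivated vinylogous ester, so the diene should add to the methyl-bearing C=C; its nucleophilic CH2 terminus next to the silyloxy carbon bonds to the methyl-bearing carbon, β to the more electron-poor carbonyl (the future C4=O) to which the catalyst is expected to bind on its C–H side, which places the silyloxy group on C8; suprafacial addition makes the C5–H/C10–CH3 fusion cis, and the chiral boron cation shields one quinone face and so sets the quaternary C10.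

**Step 3**
Reactants: 5 cis-fused adduct
Product: 6 trans-fused enedione (5α-H,10β-CH3)-3-methoxy-10-methyl-8-(triisopropylsilyloxy)decalin-2,7-diene-1,4-dione
Conditions: 1,8-diazabicyclo[5.4.0]undec-7-ene (0.2 equiv), CH2Cl2, rt
Reagents that add atoms: none
Why: Base-catalysed epimerisation through the C4 enolate (C5 is the only enolisable ring-fusion carbon, C10 being quaternary) is a thermodynamic equilibration expected to favour the trans-fused enedione, as it does for the butadiene adduct of the same quinone; the anhydrous amidine base should leave the silyl enol ether intact.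

**Step 4**
Reactants: 6 trans-fused enedione
Product: 8 (5α-H,10β-CH3)-10-methyl-8-(triisopropylsilyloxy)decal-7-ene-1,4-dione, via 3-methoxy dione 7 (not isolated)
Conditions: SmI2 (4.5 equiv), THF/MeOH, −78 °C
Reagents that add atoms: none
Why: Single-electron reduction by divalent samarium: the ene-1,4-dione takes up two electrons to give the saturated methoxy dione 7, whose α-methoxy ketone C3–O bond is then cleaved reductively (known reduction of α-hetero-substituted ketones); the cold neutral conditions should touch neither C5 nor the silyl enol ether.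

**Step 5**
Reactants: 8 trans-decalin-1,4-dione
Product: 10 (1β,4β)-diol (5α-H,10β-CH3)-10-methyl-8-(triisopropylsilyloxy)decal-7-ene-1,4-diol, via lithium 4β-alkoxide 9 (not isolated)
Conditions: Li[HB(s-Bu)3] (1.1 equiv), THF, −78 °C; then NaBH4, MeOH, −78 → 0 °C
Reagents that add atoms: none
Why: Substrate-controlled hydride reductions: the bulky trialkylborohydride should attack only the less hindered C4 ketone along the equatorial α trajectory (the β axial path is blocked by the 1,3-diaxial C14 methyl) to give the axial 4β-alkoxide 9, and borohydride then adds axially from the α face to the neopentyl C1 ketone to give the equatorial 1β-alcohol, the usual outcome for a cyclohexanone next to an axial angular methyl.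

**Step 6**
Reactants: 10 (1β,4β)-diol; 11 methanesulfonyl chloride
Product: 12 1β-mesylate 4β-alcohol (5α-H,10β-CH3)-4β-hydroxy-10-methyl-8-(triisopropylsilyloxy)decal-7-en-1β-yl methanesulfonate
Conditions: pyridine, 0 °C
Reagents that add atoms: methanesulfonyl chloride (11), CS(=O)(=O)Cl
Why: Site-selective sulfonylation: in pyridine (no sulfene pathway) the equatorial 1β-hydroxyl should react ahead of the axial 4β-hydroxyl, which is 1,3-diaxial to the angular methyl and of the sluggish type known from 6β- and 11β-hydroxy steroids; C1 keeps its configuration.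

**Step 7**
Reactants: 12 1β-mesylate 4β-alcohol
Product: 13 trans-decalin 4-ketone 1β-mesylate (5α-H,10β-CH3)-10-methyl-4-oxo-8-(triisopropylsilyloxy)decal-7-en-1β-yl methanesulfonate
Conditions: Dess–Martin periodinane, NaHCO3, CH2Cl2, 0 °C → rt
Reagents that add atoms: none
Why: Dess–Martin oxidation of the hindered axial alcohol under buffered neutral conditions should give the ketone without loss of the mesylate or epimerisation at C5.

**Step 8**
Reactants: 13 trans-decalin 4-ketone 1β-mesylate
Product: 15 tricyclic cyclopropyl ketone (1α-H,3α-H,5α-H,10β-CH3; C2 on the β face) with the 7-ene 8-silyloxy group, via lithium 3-enolate 14 (not isolated)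
Conditions: LiN(i-Pr)2 (1.05 equiv), THF, −78 °C; then DMPU, −78 → 0 °C
Reagents that add atoms: none
Why: LiN(i-Pr)2 at −78 °C should remove a proton from the unhindered C3 methylene and not from the tertiary ring-fusion C5–H, giving the lithium 3-enolate 14 under kinetic control; on warming with DMPU the enolate carbon C3 displaces the mesylate at C1 in an intramolecular SN2 alkylation, the known 1,3-elimination of γ-sulfonyloxy cyclohexanones to bicyclo[3.1.0]hexan-2-ones. The closure is 3-exo-tet and forms the C1–C3 bond, which makes the cyclopropane C1–C2–C3 and by the same bond turns six-membered ring A into the five-membered ring C10–C1–C3–C4–C5 (transannular closure within ring A). In the chair of ring A the equatorial C1–O bond is antiperiplanar to the C2–C3 bond, so its rear lobe points across the ring at C3, and no C2–H is antiperiplanar to it for an E2 loss of the mesylate. C1 is inverted and C3 becomes a stereocentre: C1 and C3 are joined on the lower face of the chair, which leaves both new C–H bonds α and C2 on the β face beside the C14 methyl, so both centres are dictated by the rigid trans-decalin fixed at C5 and C10. The selectivity needed is enolisation toward C3 and not C5 (C5 attack would close the C1–C5 cyclopropane, and enolate exchange would epimerise C5); it is secured by irreversible deprotonation of the less hindered α-carbon with a slight excess of amide, so that no free ketone remains as a proton shuttle, and by the lack of an enolisable hydrogen on the cyclopropane side of the product.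

**Step 9**
Reactants: 15 tricyclic cyclopropyl ketone; 16 dimethyltitanocene Cp2Ti(CH3)2
Product: 17 C4-methylene tricycle (1α-H,3α-H,5α-H,10β-CH3) with the 7-ene 8-silyloxy group
Conditions: toluene, 65 °C, dark
Reagents that add atoms: dimethyltitanocene Cp2Ti(CH3)2 (16), C[Ti](C)(C1C=CC=C1)C1C=CC=C1
Why: Petasis methylenation (thermal generation of Cp2Ti=CH2, [2+2] addition to the ketone and cycloreversion) is non-basic, so the epimerisable C5–H next to the carbonyl and the silyl enol ether should not be disturbed.

**Step 10**
Reactants: 17 C4-methylene tricycle; 18 ethyl pyruvate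
Product: 19 aldol adduct ethyl 2-hydroxy-2-(8-oxo-lindena-4(15)-en-7-yl)propanoate (C7 and C11 as a mixture)
Conditions: TiCl4 (1.1 equiv), CH2Cl2, −78 °C; aqueous work-up
Reagents that add atoms: ethyl pyruvate (18), CCOC(=O)C(C)=O
Why: Mukaiyama aldol addition: the silyl enol ether carried from step 2 makes C7 the only nucleophilic carbon (no C7/C9 enolate question) and should add to the TiCl4-chelated α-keto ester far faster than the 1,1-disubstituted alkene could act as an ene donor; the new centres C7 and C11 are formed without control and are removed in step 11.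

**Step 11**
Reactants: 19 aldol adduct
Product: 21 chloranthalactone A (lindena-4(15),7(11),8-trien-12,8-olide; 1α-H,3α-H,5α-H,10β-CH3), via 8-hydroxy butenolide 20 (not isolated)
Conditions: p-toluenesulfonic acid monohydrate (0.2 equiv), toluene, 80 °C
Reagents that add atoms: none
Why: Acid-catalysed butenolide annulation: dehydration of the β-hydroxy ketone gives C7=C11, the C8 carbonyl closes onto the ester through its hemiketal with loss of ethanol to give the 8-hydroxy butenolide 20, and a second dehydration toward C9 gives the γ-alkylidene butenolide; catalytic acid at moderate temperature is chosen to spare the vinylcyclopropane.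

**Step 12**
Reactants: 21 chloranthalactone A (two molecules)
Product: 22 target CNP0265879.1 (head-to-head anti cyclobutane dimer)
Conditions: hν (medium-pressure Hg lamp, Pyrex filter), degassed hexane, rt
Reagents that add atoms: second molecule of chloranthalactone A (21), C=C1[C@H]2C[C@H]2[C@@]2(C)[C@H]1CC1=C(C)C(=O)OC1=C2
Why: [2+2] photodimerisation of the enol-lactone C8=C9 bond of a γ-alkylidene butenolide (the reaction type of protoanemonin to anemonin): head-to-head union forms C8–C8' and C9–C9', each monomer should react on its α face away from the C14 methyl and the cyclopropane methylene, and the two lactone rings take the anti orientation, which gives the C2-symmetric cyclobutane and sets C8, C9, C8' and C9' under substrate control.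

**Compound list**

1 | but-3-en-2-one | CC(=O)C=C | starting material
2 | triisopropylsilyl trifluoromethanesulfonate | CC(C)[Si](C(C)C)(C(C)C)OS(=O)(=O)C(F)(F)F | starting material
3 | 2-(triisopropylsilyloxy)buta-1,3-diene | C=CC(=C)O[Si](C(C)C)(C(C)C)C(C)C | intermediate
4 | 2-methoxy-5-methyl-1,4-benzoquinone | COC1=CC(=O)C(C)=CC1=O | starting material
5 | cis-fused Diels–Alder adduct (5β-H, 10β-CH3; 2-ene-1,4-dione with 3-OMe; 7-ene with 8-OSi(i-Pr)3) | O=C1C(OC)=CC(=O)[C@]2(C)CC(O[Si](C(C)C)(C(C)C)C(C)C)=CC[C@H]12 | intermediate
6 | trans-fused enedione (5α-H, 10β-CH3; otherwise as 5) | O=C1C(OC)=CC(=O)[C@]2(C)CC(O[Si](C(C)C)(C(C)C)C(C)C)=CC[C@@H]12 | intermediate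
7 | 3-methoxy trans-decal-7-ene-1,4-dione (5α-H, 10β-CH3, 8-OSi(i-Pr)3; C3 undefined; not isolated) | O=C1C(OC)CC(=O)[C@]2(C)CC(O[Si](C(C)C)(C(C)C)C(C)C)=CC[C@@H]12 | intermediate
8 | trans-decal-7-ene-1,4-dione (5α-H, 10β-CH3, 8-OSi(i-Pr)3) | O=C1CCC(=O)[C@]2(C)CC(O[Si](C(C)C)(C(C)C)C(C)C)=CC[C@@H]12 | intermediate
9 | lithium 4β-alkoxide of the 1-ketone (5α-H, 10β-CH3, 7-ene, 8-OSi(i-Pr)3; not isolated) | [Li+].[O-][C@H]1CCC(=O)[C@]2(C)CC(O[Si](C(C)C)(C(C)C)C(C)C)=CC[C@@H]12 | intermediate
10 | (1β,4β)-diol (5α-H, 10β-CH3, 7-ene, 8-OSi(i-Pr)3) | O[C@H]1CC[C@@H](O)[C@]2(C)CC(O[Si](C(C)C)(C(C)C)C(C)C)=CC[C@@H]12 | intermediate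
11 | methanesulfonyl chloride | CS(=O)(=O)Cl | starting material
12 | 1β-mesylate 4β-alcohol (5α-H, 10β-CH3, 7-ene, 8-OSi(i-Pr)3) | O[C@H]1CC[C@@H](OS(C)(=O)=O)[C@]2(C)CC(O[Si](C(C)C)(C(C)C)C(C)C)=CC[C@@H]12 | intermediate
13 | trans-decalin 4-ketone 1β-mesylate (5α-H, 10β-CH3, 7-ene, 8-OSi(i-Pr)3), key-step precursor | O=C1CC[C@@H](OS(C)(=O)=O)[C@]2(C)CC(O[Si](C(C)C)(C(C)C)C(C)C)=CC[C@@H]12 | intermediate
14 | lithium 3-enolate of 13 (C3=C4–OLi; not isolated) | [Li+].[O-]C1=CC[C@@H](OS(C)(=O)=O)[C@]2(C)CC(O[Si](C(C)C)(C(C)C)C(C)C)=CC[C@@H]12 | intermediate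
15 | tricyclic cyclopropyl ketone (cyclopropane C1–C2–C3 with C2 β; 1α-H, 3α-H, 5α-H, 10β-CH3; 4-oxo; 7-ene, 8-OSi(i-Pr)3), key-step product | O=C1[C@H]2C[C@H]2[C@@]2(C)[C@H]1CC=C(O[Si](C(C)C)(C(C)C)C(C)C)C2 | intermediate
16 | dimethyltitanocene Cp2Ti(CH3)2 | C[Ti](C)(C1C=CC=C1)C1C=CC=C1 | starting material
17 | C4-methylene tricycle (4(15)-ene; otherwise as 15) | C=C1[C@H]2C[C@H]2[C@@]2(C)[C@H]1CC=C(O[Si](C(C)C)(C(C)C)C(C)C)C2 | intermediate
18 | ethyl pyruvate | CCOC(=O)C(C)=O | starting material
19 | aldol adduct, ethyl 2-hydroxy-2-(8-oxo-lindena-4(15)-en-7-yl)propanoate (C7, C11 undefined) | C=C1[C@H]2C[C@H]2[C@@]2(C)[C@H]1CC(C(C)(O)C(=O)OCC)C(=O)C2 | intermediate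
20 | 8-hydroxy butenolide (7(11)-ene-12,8-olide with 8-OH; C8 undefined; not isolated) | C=C1[C@H]2C[C@H]2[C@@]2(C)[C@H]1CC1=C(C)C(=O)OC1(O)C2 | intermediate
21 | chloranthalactone A (lindena-4(15),7(11),8-trien-12,8-olide) | C=C1[C@H]2C[C@H]2[C@@]2(C)[C@H]1CC1=C(C)C(=O)OC1=C2 | intermediate
22 | CNP0265879.1, head-to-head anti [2+2] dimer (C8–C8', C9–C9'; both new bonds on the α faces) | C=C1[C@H]2C[C@H]2[C@@]2(C)[C@H]1CC1=C(C)C(=O)O[C@]13[C@H]2[C@H]1[C@@]2(C)[C@@H]4C[C@@H]4C(=C)[C@@H]2CC2=C(C)C(=O)O[C@@]213 | target

**Step count and risks**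

Total step count: 12. Longest linear sequence: 12 steps (1 → 3 → … → 22); 11 steps from quinone 4.

Steps most likely to fail:

Step 2. The catalyst may bind the more basic vinylogous-ester carbonyl of 4 and not the carbonyl next to the reacting C–H. That could slow turnover, reverse the orientation of the diene, or give poor facial discrimination at the trisubstituted alkene. Fallback, setting out from 3 and 4 and coming back at 6: the uncatalysed thermal cycloaddition (toluene, 80 °C), whose orientation is governed by the same electron-poor carbonyl, should give racemic adduct, that is 5 together with its enantiomer ent-5 F1. Epimerisation as in step 3 should then give 6 together with ent-6 F2, and 6 is separated from F2 by preparative chromatography on a chiral stationary phase.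

Step 8. Closure at the neopentyl C1 may be slow enough for proton exchange among enolates, so that enolisation moves toward C5. The result would be loss of the trans ring fusion or closure of the C1–C5 cyclopropane. Fallback, setting out from 13 and coming back at 15: condensation with 1,1-dimethylhydrazine (cat. AcOH, EtOH) should give the N,N-dimethylhydrazone F3. Its azaenolate, formed with LiN(i-Pr)2 regiospecifically at the CH2 carbon C3 and not prone to equilibration, should alkylate C1 to give the cyclised hydrazone F4. Two-phase hydrolysis (aqueous oxalic acid/Et2O) then returns ketone 15.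

Step 6. Sulfonylation may spread to the 4β-hydroxyl or go twice, so that the two oxygens are not cleanly differentiated. Fallback, setting out from 8 and coming back at 12: reduction with Li[HB(s-Bu)3] alone and work-up should give the isolated 4β-hydroxy 1-ketone F5. Silylation (TMSOTf, 2,6-lutidine) gives the 4β-trimethylsilyl ether ketone F6, and NaBH4 gives its 1β-alcohol F7. Mesylation (MsCl, Et3N), now with a single free hydroxyl, gives the 1β-mesylate 4β-silyl ether F8, and K2CO3/MeOH at 0 °C removes the trimethylsilyl group to give 12.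

**Further compounds**

F1 | step 2 | ent-5, enantiomer of the cis-fused adduct | O=C1C(OC)=CC(=O)[C@@]2(C)CC(O[Si](C(C)C)(C(C)C)C(C)C)=CC[C@@H]12
F2 | step 2 | ent-6, enantiomer of the trans-fused enedione | O=C1C(OC)=CC(=O)[C@@]2(C)CC(O[Si](C(C)C)(C(C)C)C(C)C)=CC[C@H]12
F3 | step 8 | N,N-dimethylhydrazone of 13 | CN(C)N=C1CC[C@@H](OS(C)(=O)=O)[C@]2(C)CC(O[Si](C(C)C)(C(C)C)C(C)C)=CC[C@@H]12
F4 | step 8 | N,N-dimethylhydrazone of 15 | CN(C)N=C1[C@H]2C[C@H]2[C@@]2(C)[C@H]1CC=C(O[Si](C(C)C)(C(C)C)C(C)C)C2
F5 | step 6 | 4β-hydroxy 1-ketone (5α-H, 10β-CH3, 7-ene, 8-OSi(i-Pr)3) | O[C@H]1CCC(=O)[C@]2(C)CC(O[Si](C(C)C)(C(C)C)C(C)C)=CC[C@@H]12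
F6 | step 6 | 4β-trimethylsilyloxy 1-ketone | C[Si](C)(C)O[C@H]1CCC(=O)[C@]2(C)CC(O[Si](C(C)C)(C(C)C)C(C)C)=CC[C@@H]12
F7 | step 6 | 4β-trimethylsilyloxy 1β-alcohol | C[Si](C)(C)O[C@H]1CC[C@@H](O)[C@]2(C)CC(O[Si](C(C)C)(C(C)C)C(C)C)=CC[C@@H]12
F8 | step 6 | 4β-trimethylsilyloxy 1β-mesylate | C[Si](C)(C)O[C@H]1CC[C@@H](OS(C)(=O)=O)[C@]2(C)CC(O[Si](C(C)C)(C(C)C)C(C)C)=CC[C@@H]12
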